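The earlier runs and the new flask stem from a simulated flask with made-up constants.

The coupling partner, as I read these runs, is paid out a second time: substrate and partner make target, and target then meets partner again and is lost.

| flask | substrate | coupling partner | time |
|---|---|---|---|
| epsilon | 200 mM | 240 mM |  |
| delta | 120 mM | 160 mM |  |
| beta | 300 mM | 240 mM |  |
| zeta | 200 mM | 120 mM |  |
| gamma | 200 mM | 240 mM | 28 min |

| run | time / min | [target] / mM |
|---|---|---|
| epsilon run | 0.25 | 5.6 |
| epsilon run | 0.75 | 16.8 |
| epsilon run | 1.4 | 29.1 |
| epsilon run | 2.3 | 41.1 |
| epsilon run | 3.3 | 49.8 |
| epsilon run | 4.4 | 57.3 |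
| epsilon run | 5.6 | 61.4 |
| epsilon run | 6.9 | 63.1 |
| delta run | 0.25 | 3.8 |
| delta run | 0.75 | 8.2 |
| delta run | 1.4 | 13.7 |
| delta run | 2.3 | 20.3 |
| delta run | 3.3 | 26.8 |
| delta run | 4.4 | 30.6 |
| delta run | 5.6 | 35.0 |
| delta run | 6.9 | 37.0 |
| beta run | 0.25 | 8.6 |
| beta run | 0.75 | 23.2 |
| beta run | 1.4 | 38.6 |
| beta run | 2.3 | 55.1 |
| beta run | 3.3 | 68.5 |
| beta run | 4.4 | 79.2 |
| beta run | 5.6 | 86.5 |
| beta run | 6.9 | 89.6 |
| zeta run | 0.25 | 3.3 |
| zeta run | 0.75 | 10.2 |
| zeta run | 1.4 | 16.8 |
| zeta run | 2.3 | 25.1 |
| zeta run | 3.3 | 32.4 |
| zeta run | 4.4 | 40.1 |
| zeta run | 5.6 | 44.1 |
| zeta run | 6.9 | 48.2 |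

(scatter of a reading: 0.6 mM)

1. order of the initial rate in [substrate], near the charge of the epsilon run, the rate being that where two percent of its substrate are target (one fixed amount of target, the same in the runs compared)
2. order of the initial rate in [coupling partner], near the charge of the epsilon run, the rate being that where two percent of its substrate are target
3. target in the gamma run at 28 min, as a share of the substrate charged

- Overall: substrate + coupling partner -> target.
- Constant volume, constant temperature.
- What is held in complexes is read along with the free species.
- "The second partner" is coupling partner.
- An order is taken over about fifteen percent of the charge, up and down.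

If both steps take one partner, the partner cancels at the fork, and the stall share of the substrate charge S should hardly depend on the charge. I therefore treat the last epsilon reading P as the peak, where target is lost as fast as it is made. For a ratio of loss to making near 1 this gives:

κ ≈ 2 ln(S/P) − 1 = 1.31

This κ is my apparent selectivity factor, the ratio of loss to making that a plain two-step picture needs in order to match the stall, read from the readings and not a measured ratio of rate constants. The delta and beta runs read 1.35 and 1.42, so κ nearly holds across those charges.

At the stall the substrate fraction left is x = κ^(1/(1−κ)) = 0.418. Each substrate turned costs one partner and each target lost costs another, so the partner spent per substrate charged is: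

b = 2(1 − x) − P/S = 0.848

One number is not quite enough, because the zeta run charges 120 mM against the 170 mM its stall would cost, so partner per substrate matters too.

The gamma run has the epsilon charge, which leaves 70.3 mM of partner past the stall. There each substrate turned costs about two partners, so I take the end fraction as:

x = 0.242

Target is then (x − x^κ)/(κ − 1) = 27.8% of the charge, assuming 28 min is long enough to get there.

The forecast gives orders 0.8 and 0.72 and a share of 33% (range 31.5% to 37%), saying “At 28 min, gamma should sit on the plateau”.

The flask gives orders 0.89 and 0.81 and a share of 25.7%, which is 2.1 percentage points below my reckoning.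

    substrate + coupling partner ⇌ target + by-product (0.8820 /M/min, 0.1620 /M/min)
    substrate + coupling partner ⇌ idle substrate-reagent adduct, settled at all times (1.590 /M)
    target + coupling partner → side product (0.8280 /M/min)

The gamma share stands low because of the path from target and partner to side product: without that path the same gamma run gives 72.7% instead of 25.7%. With κ at 1.31, the partner bill 170 mM stays above the zeta charge of 120 mM, and the zeta run brings target to a quarter of its substrate at 7.49 min.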